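The route rests on removing C2 from the epoxycyclohexenone ring. C2 is sp2 and stereochemically silent. It lies between the C1 carbonyl and C3–H and carries the nitrogen. The precursor is therefore a cyclopentanone silyl enol ether (C1, C3, C4, C5, C6). It already holds the C4 carbinol and the C5–C6 oxirane in final configuration, all relayed from the single bought stereocentre of (R)-4-silyloxycyclopentenone. Dibromocarbene adds to C1=C3 and the strained adduct opens electrocyclically. This one operation inserts C2, enlarges the carbocycle from five to six members, creates the C2=C3 enone and leaves bromine on C2. That bromine is the handle for palladium-catalysed amidation with the separately made dienamide.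

Key step: step 8

Numbering used throughout (also for the five-membered precursors): C1 ketone carbon, C2 nitrogen-bearing carbon, C3 olefinic CH, C4 carbinol carbon, C5 and C6 oxirane carbons (C6 next to C1). In the target the C4 hydroxyl is trans to the oxirane oxygen.

Assumption: Pseudomonas fluorescens lipase acetylates the hydroxymethyl group next to the (S)-configured centre of meso-diol 14. If the enzyme showed the opposite sense, the two termini of the monoacetate would be elaborated in reverse order.

Step 1
Reactants: 1 (R)-4-(tert-butyldimethylsilyloxy)cyclopent-2-en-1-one; 2 (5-bromopentyloxy)(tert-butyl)dimethylsilane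
Product: 4 (1S,4R)-4-(tert-butyldimethylsilyloxy)-1-[5-(tert-butyldimethylsilyloxy)pentyl]cyclopent-2-en-1-ol, via Grignard reagent 3 (not isolated)
Conditions: 2, Mg, THF, rt → 40 °C; then 1, LaCl3·2LiCl, THF, −78 → −30 °C; aq. NH4Cl
Reagents that add atoms: magnesium, [Mg] (held in 3 only)
Why: Lanthanide-assisted Grignard 1,2-addition, in which LaCl3 suppresses enolisation and conjugate addition and the nucleophile should approach the flat enone opposite to the silyloxy group, which sets C4 with the new hydroxyl cis to OTBS.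

Step 2
Reactants: 4
Product: 5 triethylsilyl ether of 4 (C4–OTES and C1–OTBS on the same ring face)
Conditions: TESOTf, 2,6-lutidine, CH2Cl2, −78 → 0 °C
Reagents that add atoms: triethylsilyl triflate, CC[Si](CC)(CC)OS(=O)(=O)C(F)(F)F
Why: Silyl triflate silylation of a hindered tertiary alcohol, which removes the hydrogen-bond directing effect of the free hydroxyl and puts a second bulky group on that ring face.

Step 3
Reactants: 5
Product: 6 (1S,2S,4R,5R)-4-(tert-butyldimethylsilyloxy)-2-[5-(tert-butyldimethylsilyloxy)pentyl]-2-(triethylsilyloxy)-6-oxabicyclo[3.1.0]hexane (oxirane trans to both ring silyloxy groups)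
Conditions: mCPBA, NaHCO3, CH2Cl2, 0 °C → rt
Reagents that add atoms: 3-chloroperbenzoic acid, OOC(=O)c1cccc(Cl)c1
Why: Prilezhaev epoxidation, in which the peracid should attack the face opposite to the two cis silyloxy groups, so that C5 and C6 are set trans to the C4 oxygen by substrate control.

Step 4
Reactants: 6
Product: 7 (1S,2S,4R,5S)-2-(5-hydroxypentyl)-6-oxabicyclo[3.1.0]hexane-2,4-diol (both ring hydroxyls trans to the oxirane)
Conditions: Et3N·3HF, MeCN, rt → 40 °C
Reagents that add atoms: none
Why: Fluoride-mediated global desilylation in a weakly acidic medium, where no alkoxide forms, so that epoxide migration (Payne rearrangement) of the trans epoxy alcohols is avoided and the deactivated oxirane stays closed.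

Step 5
Reactants: 7
Product: 8 5-[(1S,2S,5R)-2-hydroxy-4-oxo-6-oxabicyclo[3.1.0]hexan-2-yl]pentanoic acid
Conditions: AZADO (cat.), PhI(OAc)2, MeCN/pH 7 phosphate buffer, 0 °C → rt
Reagents that add atoms: water, O
Why: Oxoammonium (nitroxyl radical) catalysed oxidation, which takes the primary alcohol through the aldehyde hydrate to the acid and the secondary alcohol to the C1 ketone, leaves the tertiary C4 hydroxyl untouched and erases the relay stereocentre once it has done its work.

Step 6
Reactants: 8
Product: 9 2-(trimethylsilyl)ethyl 5-[(1S,2S,5R)-2-hydroxy-4-oxo-6-oxabicyclo[3.1.0]hexan-2-yl]pentanoate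
Conditions: Me3SiCH2CH2OH, EDC·HCl, DMAP (cat.), CH2Cl2, 0 °C → rt
Reagents that add atoms: 2-(trimethylsilyl)ethanol, C[Si](C)(C)CCO
Why: Steglich esterification under nearly neutral conditions, which the β-hydroxy ketone tolerates and in which the hindered tertiary hydroxyl does not compete with the primary alcohol reagent.

Step 7
Reactants: 9
Product: 10 2-(trimethylsilyl)ethyl 5-[(1S,2S,5R)-2,4-bis(triethylsilyloxy)-6-oxabicyclo[3.1.0]hex-3-en-2-yl]pentanoate
Conditions: TESOTf (excess), Et3N, CH2Cl2, −78 → 0 °C
Reagents that add atoms: triethylsilyl triflate, CC[Si](CC)(CC)OS(=O)(=O)C(F)(F)F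
Why: O-silylation followed by soft enolisation in one flask, regioselective for C3 because enolisation toward C6 would place a double bond on an oxirane carbon, and mild enough that the β-silyloxy group is not eliminated.

Step 8
Reactants: 10
Product: 12 2-(trimethylsilyl)ethyl 5-[(1S,2S,6R)-4-bromo-5-oxo-2-(triethylsilyloxy)-7-oxabicyclo[4.1.0]hept-3-en-2-yl]pentanoate, via dibromocyclopropane 11 (not isolated)
Conditions: CHBr3, KOtBu (excess), pentane, −30 °C → rt
Reagents that add atoms: bromoform, BrC(Br)Br
Why: α-Elimination of HBr from bromoform gives dibromocarbene, which adds in a concerted [2+1] manner to the C1=C3 silyl enol ether, the only electron-rich alkene of 10, to give the 6,6-dibromo-1-silyloxybicyclo[3.1.0]hexane 11. Pushed by the silyloxy lone pair and by ring strain, 11 undergoes disrotatory two-electron electrocyclic opening with loss of the endo bromide (Woodward–Hoffmann–DePuy rule), so that the old C1–C3 bond breaks, the carbene carbon ends as C2 between C1 and C3, and tert-butoxide takes the silyl group from the silyloxyallyl cation to release the 2-bromoenone 12. This is the known dihalocarbene ring enlargement of cyclic silyl enol ethers to 2-halocycloalk-2-enones. The three-membered ring is closed by the [2+1] cycloaddition, whereas the six-membered ring is not closed by a cyclisation but arises when the zero-atom bridge of the bicycle is cut. No lasting stereocentre is made, because the two transient centres at C1 and C3 return to sp2 and the face of carbene attack is therefore irrelevant, while C4, C5 and C6 are spectators. The step needs chemoselectivity for the enol ether over ester, oxirane and silyl ether, which the electrophilic carbene secures, the excess alkoxide keeps silyl bromide away from the oxirane, and the place of bromine on C2 is fixed by the mechanism.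

Step 9
Reactants: 13 meso-2,4-dimethylglutaric anhydride, (3R,5S)-3,5-dimethyloxane-2,6-dione
Product: 14 meso-(2R,4S)-2,4-dimethylpentane-1,5-diol
Conditions: LiAlH4, THF, 0 °C → reflux; aq. NaOH work-up
Reagents that add atoms: none
Why: Hydride reduction of a cyclic anhydride to the diol, which does not touch the two syn methyl-bearing centres.

Step 10
Reactants: 14
Product: 15 (2R,4S)-5-acetoxy-2,4-dimethylpentan-1-ol
Conditions: Pseudomonas fluorescens lipase, vinyl acetate, THF, rt
Reagents that add atoms: vinyl acetate, C=COC(C)=O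
Why: Enzymatic desymmetrising transesterification of a meso-diol, irreversible because the enol tautomerises to acetaldehyde, in which the catalyst tells the enantiotopic hydroxymethyl groups apart and so fixes both side-chain stereocentres at once.

Step 11
Reactants: 15
Product: 16 (2S,4R)-2,4-dimethyl-5-oxopentyl acetate
Conditions: TEMPO (cat.), PhI(OAc)2, CH2Cl2, rt
Reagents that add atoms: none
Why: Oxoammonium-catalysed oxidation of a primary alcohol that stops at the aldehyde in the absence of water and should not epimerise the α-methyl centre.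

Step 12
Reactants: 16
Product: 17 (2S,4R)-2,4,6-trimethylhept-5-en-1-yl acetate
Conditions: iPrPPh3I, NaHMDS, THF, 0 °C; then 16, −78 °C → rt
Reagents that add atoms: isopropyltriphenylphosphonium iodide, CC(C)[P+](c1ccccc1)(c1ccccc1)c1ccccc1.[I-]
Why: Wittig olefination with a non-stabilised ylide, which reacts with the aldehyde at low temperature much faster than with the acetate or the α-hydrogen and raises no alkene geometry issue.

Step 13
Reactants: 17
Product: 18 (2S,4R)-2,4,6-trimethylhept-5-en-1-ol
Conditions: K2CO3 (cat.), MeOH, rt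
Reagents that add atoms: none
Why: Base-catalysed transesterification (methanolysis) of the acetate, with no acidic stereocentre in the substrate.

Step 14
Reactants: 18
Product: 19 (2S,4R)-2,4,6-trimethylhept-5-enal
Conditions: TEMPO (cat.), PhI(OAc)2, CH2Cl2, rt
Reagents that add atoms: none
Why: Oxoammonium-catalysed alcohol oxidation, which leaves the trisubstituted alkene alone and should keep the α-centre intact.

Step 15
Reactants: 19
Product: 20 (2E,4S,6R)-4,6,8-trimethylnona-2,7-dienamide
Conditions: (EtO)2P(O)CH2CONH2, LiCl, DBU, MeCN, 0 °C → rt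
Reagents that add atoms: diethyl (2-amino-2-oxoethyl)phosphonate, CCOP(=O)(CC(N)=O)OCC
Why: Horner–Wadsworth–Emmons olefination under Masamune–Roush conditions, in which the lithium-chelated stabilised phosphonate anion should give the (E)-acrylamide and the weak amine base spares the α-stereocentre of the aldehyde.

Step 16
Reactants: 12; 20
Product: 21 2-(trimethylsilyl)ethyl 5-[(1S,2S,6R)-5-oxo-2-(triethylsilyloxy)-4-{[(2E,4S,6R)-4,6,8-trimethylnona-2,7-dienoyl]amino}-7-oxabicyclo[4.1.0]hept-3-en-2-yl]pentanoate
Conditions: Pd2(dba)3 (cat.), Xantphos, Cs2CO3, toluene, 50 °C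
Reagents that add atoms: none
Why: Palladium-catalysed vinylic amidation (Buchwald–Hartwig type), in which zerovalent palladium inserts into the activated C2–Br bond of the α-bromoenone, the deprotonated primary amide binds and the wide-bite-angle Xantphos complex reductively eliminates the C2–N bond with retention of the ring alkene, all stereocentres of both halves being spectators.

Step 17
Reactants: 21
Product: 22 5-[(1S,2S,6R)-2-hydroxy-5-oxo-4-{[(2E,4S,6R)-4,6,8-trimethylnona-2,7-dienoyl]amino}-7-oxabicyclo[4.1.0]hept-3-en-2-yl]pentanoic acid (target)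
Conditions: TASF, DMF/H2O, 0 °C → rt; then cold dilute HCl to pH 4
Reagents that add atoms: none
Why: Fluoride-induced global desilylation, in which attack on silicon frees the C4 hydroxyl and fragments the 2-(trimethylsilyl)ethyl ester to carboxylate, ethene and Me3SiF, while water protonates the C4 alkoxide at once so that Payne-type epoxide migration is held back.

Compound list
1 | (R)-4-(tert-butyldimethylsilyloxy)cyclopent-2-en-1-one | O=C1C=C[C@H](O[Si](C)(C)C(C)(C)C)C1 | starting material
2 | (5-bromopentyloxy)(tert-butyl)dimethylsilane | BrCCCCCO[Si](C)(C)C(C)(C)C | starting material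
3 | [5-(tert-butyldimethylsilyloxy)pentyl]magnesium bromide | Br[Mg]CCCCCO[Si](C)(C)C(C)(C)C | intermediate
4 | (1S,4R)-4-(tert-butyldimethylsilyloxy)-1-[5-(tert-butyldimethylsilyloxy)pentyl]cyclopent-2-en-1-ol | C1[C@@](O)(CCCCCO[Si](C)(C)C(C)(C)C)C=C[C@@H]1O[Si](C)(C)C(C)(C)C | intermediate
5 | triethylsilyl ether of 4 | C1[C@@](O[Si](CC)(CC)CC)(CCCCCO[Si](C)(C)C(C)(C)C)C=C[C@@H]1O[Si](C)(C)C(C)(C)C | intermediate
6 | (1S,2S,4R,5R)-4-(tert-butyldimethylsilyloxy)-2-[5-(tert-butyldimethylsilyloxy)pentyl]-2-(triethylsilyloxy)-6-oxabicyclo[3.1.0]hexane | C1[C@@](O[Si](CC)(CC)CC)(CCCCCO[Si](C)(C)C(C)(C)C)[C@H]2O[C@H]2[C@@H]1O[Si](C)(C)C(C)(C)C | intermediate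
7 | (1S,2S,4R,5S)-2-(5-hydroxypentyl)-6-oxabicyclo[3.1.0]hexane-2,4-diol | C1[C@@](O)(CCCCCO)[C@H]2O[C@H]2[C@@H]1O | intermediate
8 | 5-[(1S,2S,5R)-2-hydroxy-4-oxo-6-oxabicyclo[3.1.0]hexan-2-yl]pentanoic acid | C1[C@@](O)(CCCCC(=O)O)[C@H]2O[C@H]2C1=O | intermediate
9 | 2-(trimethylsilyl)ethyl 5-[(1S,2S,5R)-2-hydroxy-4-oxo-6-oxabicyclo[3.1.0]hexan-2-yl]pentanoate | C1[C@@](O)(CCCCC(=O)OCC[Si](C)(C)C)[C@H]2O[C@H]2C1=O | intermediate
10 | 2-(trimethylsilyl)ethyl 5-[(1S,2S,5R)-2,4-bis(triethylsilyloxy)-6-oxabicyclo[3.1.0]hex-3-en-2-yl]pentanoate | CC[Si](CC)(CC)OC1=C[C@@](O[Si](CC)(CC)CC)(CCCCC(=O)OCC[Si](C)(C)C)[C@H]2O[C@@H]12 | intermediate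
11 | 2-(trimethylsilyl)ethyl 5-[7,7-dibromo-1,5-bis(triethylsilyloxy)-3-oxatricyclo[4.1.0.0(2,4)]heptan-5-yl]pentanoate (CBr2 bridge across C1–C3, drawn trans to the oxirane; the other face converges on the same 12) | CC[Si](CC)(CC)O[C@@]12C(Br)(Br)[C@@H]1[C@@](O[Si](CC)(CC)CC)(CCCCC(=O)OCC[Si](C)(C)C)[C@H]3O[C@@H]23 | intermediate
12 | 2-(trimethylsilyl)ethyl 5-[(1S,2S,6R)-4-bromo-5-oxo-2-(triethylsilyloxy)-7-oxabicyclo[4.1.0]hept-3-en-2-yl]pentanoate | BrC1=C[C@@](O[Si](CC)(CC)CC)(CCCCC(=O)OCC[Si](C)(C)C)[C@H]2O[C@H]2C1=O | intermediate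
13 | meso-2,4-dimethylglutaric anhydride | C[C@@H]1C[C@H](C)C(=O)OC1=O | starting material
14 | meso-(2R,4S)-2,4-dimethylpentane-1,5-diol | OC[C@H](C)C[C@H](C)CO | intermediate
15 | (2R,4S)-5-acetoxy-2,4-dimethylpentan-1-ol | OC[C@H](C)C[C@H](C)COC(C)=O | intermediate
16 | (2S,4R)-2,4-dimethyl-5-oxopentyl acetate | O=C[C@H](C)C[C@H](C)COC(C)=O | intermediate
17 | (2S,4R)-2,4,6-trimethylhept-5-en-1-yl acetate | CC(C)=C[C@H](C)C[C@H](C)COC(C)=O | intermediate
18 | (2S,4R)-2,4,6-trimethylhept-5-en-1-ol | CC(C)=C[C@H](C)C[C@H](C)CO | intermediate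
19 | (2S,4R)-2,4,6-trimethylhept-5-enal | CC(C)=C[C@H](C)C[C@H](C)C=O | intermediate
20 | (2E,4S,6R)-4,6,8-trimethylnona-2,7-dienamide | CC(C)=C[C@H](C)C[C@H](C)/C=C/C(N)=O | intermediate
21 | fully protected coupling product (C4–OTES, 2-(trimethylsilyl)ethyl ester) | CC(C)=C[C@H](C)C[C@H](C)/C=C/C(=O)NC1=C[C@@](O[Si](CC)(CC)CC)(CCCCC(=O)OCC[Si](C)(C)C)[C@H]2O[C@H]2C1=O | intermediate
22 | 5-[(1S,2S,6R)-2-hydroxy-5-oxo-4-{[(2E,4S,6R)-4,6,8-trimethylnona-2,7-dienoyl]amino}-7-oxabicyclo[4.1.0]hept-3-en-2-yl]pentanoic acid | CC(C)=C[C@H](C)C[C@H](C)/C=C/C(=O)NC1=C[C@@](O)(CCCCC(=O)O)[C@H]2O[C@H]2C1=O | target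

Total step count: 17.
Longest linear sequence: 10 steps (steps 1–8, 16 and 17). The side-chain branch runs over 9 steps (steps 9–15, 16 and 17).

Steps most likely to fail

1. Step 8.
- What may go wrong: carbene transfer to the enol ether next to the quaternary C4 may be slow. tert-Butoxide may desilylate the enol ether before cyclopropanation. Base or tribromomethyl anion may attack the freshly formed epoxy bromoenone.
- Fallback, from 10 back to 21: the one-carbon enlargement is carried out with methylene instead, and the halogen is added afterwards. Et2Zn/CH2I2 (Furukawa-modified Simmons–Smith cyclopropanation) should give the silyloxycyclopropane F1.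
- FeCl3 in DMF (Saegusa-type oxidative ring opening of the inner cyclopropane bond) should give the ring-enlarged β-chloro ketone F2. NaOAc in MeOH should then eliminate it to the epoxy enone F3.
- I2/pyridine (addition–elimination α-iodination of the enone) should give the 2-iodoenone F4. This is coupled with 20 under the conditions of step 16.

2. Step 16.
- What may go wrong: carbonate or palladium may isomerise or open the α,β-epoxy ketone. The weakly nucleophilic unsaturated primary amide may bind and reductively eliminate too slowly.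
- Fallback, from 12 and 19 back to 21, metal-free: ammonia in dioxane at 0 °C should give the NH-aziridine F5. This is a Gabriel–Cromwell aziridination, that is conjugate addition at C3 followed by displacement of the C2 bromide.
- Aldehyde 19 is converted with diethylphosphonoacetic acid and LiHMDS (Horner–Wadsworth–Emmons) into (2E,4S,6R)-4,6,8-trimethylnona-2,7-dienoic acid F6.
- Carbodiimide coupling of the two gives the N-acylaziridine F7. Et3N or DBU then removes the acidic C2–H and opens the C3–N bond (E1cB) to give the 2-acylamino enone.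

3. Step 3.
- What may go wrong: facial selectivity may be poor if the pentyl chain on the lower face hinders the peracid as much as the two silyloxy groups hinder the upper face.
- Fallback, from 1 back to 6: a linear alkynyl group stands in for the chain. tert-Butyldimethyl(pent-4-yn-1-yloxy)silane and n-BuLi give the lithium acetylide F8, which should add 1,2 to 1 opposite to OTBS to give the propargylic alcohol F9.
- TESOTf/2,6-lutidine gives its triethylsilyl ether F10. mCPBA should then meet an almost unhindered lower face and give the epoxide F11.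
- H2 over Pd/C in EtOAc saturates the alkyne.

Further compounds
F1 | step 8 | 2-(trimethylsilyl)ethyl 5-[1,5-bis(triethylsilyloxy)-3-oxatricyclo[4.1.0.0(2,4)]heptan-5-yl]pentanoate (CH2 bridge across C1–C3) | CC[Si](CC)(CC)O[C@@]12C[C@@H]1[C@@](O[Si](CC)(CC)CC)(CCCCC(=O)OCC[Si](C)(C)C)[C@H]3O[C@@H]23
F2 | step 8 | 3-chloro ketone, 2-(trimethylsilyl)ethyl 5-[3-chloro-5-oxo-2-(triethylsilyloxy)-7-oxabicyclo[4.1.0]heptan-2-yl]pentanoate (chloride centre undefined, lost next) | C1C(Cl)[C@@](O[Si](CC)(CC)CC)(CCCCC(=O)OCC[Si](C)(C)C)[C@H]2O[C@H]2C1=O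
F3 | step 8 | 2-(trimethylsilyl)ethyl 5-[(1S,2S,6R)-5-oxo-2-(triethylsilyloxy)-7-oxabicyclo[4.1.0]hept-3-en-2-yl]pentanoate | C1=C[C@@](O[Si](CC)(CC)CC)(CCCCC(=O)OCC[Si](C)(C)C)[C@H]2O[C@H]2C1=O
F4 | step 8 | 2-(trimethylsilyl)ethyl 5-[(1S,2S,6R)-4-iodo-5-oxo-2-(triethylsilyloxy)-7-oxabicyclo[4.1.0]hept-3-en-2-yl]pentanoate | IC1=C[C@@](O[Si](CC)(CC)CC)(CCCCC(=O)OCC[Si](C)(C)C)[C@H]2O[C@H]2C1=O
F5 | step 16 | C2–C3 NH-aziridine of the epoxy ketone (cis-fused, face undefined, both centres lost later) | N1C2C1[C@@](O[Si](CC)(CC)CC)(CCCCC(=O)OCC[Si](C)(C)C)[C@H]3O[C@H]3C2=O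
F6 | step 16 | (2E,4S,6R)-4,6,8-trimethylnona-2,7-dienoic acid | CC(C)=C[C@H](C)C[C@H](C)/C=C/C(=O)O
F7 | step 16 | N-[(2E,4S,6R)-4,6,8-trimethylnona-2,7-dienoyl] derivative of F5 | CC(C)=C[C@H](C)C[C@H](C)/C=C/C(=O)N1C2C1[C@@](O[Si](CC)(CC)CC)(CCCCC(=O)OCC[Si](C)(C)C)[C@H]3O[C@H]3C2=O
F8 | step 3 | lithium 5-(tert-butyldimethylsilyloxy)pent-1-yn-1-ide | [Li]C#CCCCO[Si](C)(C)C(C)(C)C
F9 | step 3 | 4-(tert-butyldimethylsilyloxy)-1-[5-(tert-butyldimethylsilyloxy)pent-1-yn-1-yl]cyclopent-2-en-1-ol (OH cis to OTBS) | C1[C@@](O)(C#CCCCO[Si](C)(C)C(C)(C)C)C=C[C@@H]1O[Si](C)(C)C(C)(C)C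
F10 | step 3 | triethylsilyl ether of F9 | C1[C@@](O[Si](CC)(CC)CC)(C#CCCCO[Si](C)(C)C(C)(C)C)C=C[C@@H]1O[Si](C)(C)C(C)(C)C
F11 | step 3 | epoxide of F10 (oxirane trans to both ring silyloxy groups) | C1[C@@](O[Si](CC)(CC)CC)(C#CCCCO[Si](C)(C)C(C)(C)C)[C@H]2O[C@H]2[C@@H]1O[Si](C)(C)C(C)(C)C
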